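**Retrosynthetic overview**
1. Target 11 ⇐ dimethyl ether 10 by global O-demethylation. The two methyl ethers also fix the regiochemistry of ring closure.
2. Key disconnection C2–C1′: 10 ⇐ chromon-2-yl carbanion (β-acylvinyl d3 donor, zinc reagent 9 made from the C2–H of 6) + a nonacosyl unit released by decarboxylation of activated triacontanoic acid 8, which acts as an alkyl-halide surrogate. Both carbons are acceptor sites in normal reactivity.
3. 6 ⇐ o-hydroxyacetophenone 4 + one carbon (DMF-DMA). The benzene ring is bought. The 4-pyranone is the only ring built, and it is closed before the chain is attached.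
4. 4 ⇐ mirror-symmetric 3,5-dimethoxy-4-methylphenol 3 ⇐ 2,6-dimethoxytoluene 1 by sterically controlled C–H borylation/oxidation. In 3 the OH is para to CH3 and both ortho sites are equivalent, so only the 6-methyl series can form, never the 8-methyl series.

Assumption: the SMILES has no stereocentre or stereogenic double bond, so the target is achiral and needs no stereocontrol; the side chain is read as unbranched C29H59 (nonacosyl).

**Step 1**
Reactants: 1 2,6-dimethoxytoluene
Product: 3 3,5-dimethoxy-4-methylphenol, via aryl pinacolboronate 2 (not isolated)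
Conditions: [Ir(OMe)(cod)]2 (1.5 mol %), dtbpy (3 mol %), B2pin2 (1.0 equiv), THF, 80 °C, 16 h; then 30 % H2O2, aq NaOH (1 equiv), 0 °C → rt
Reagents that add atoms: bis(pinacolato)diboron, CC1(C)OB(OC1(C)C)B1OC(C)(C)C(C)(C)O1 (Bpin, in 2 only); hydrogen peroxide, OO (the phenol oxygen of 3)
Why: Iridium-catalysed C–H borylation (Hartwig–Miyaura type) is sterically governed, C4–H is the only ring C–H of 1 without an ortho substituent so the boronate forms there alone, and basic peroxide then converts C–B into C–OH at the same position; no stereocentre is formed.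

**Step 2**
Reactants: 3 3,5-dimethoxy-4-methylphenol
Product: 4 1-(6-hydroxy-2,4-dimethoxy-3-methylphenyl)ethan-1-one
Conditions: AcOH, BF3·OEt2 (3 equiv), 90 °C, 3 h; ice–water
Reagents that add atoms: acetic acid, CC(=O)O
Why: In this BF3-promoted Friedel–Crafts (Fries-type) C-acetylation the para position is blocked by CH3, the two ortho positions are equivalent by symmetry so only one hydroxy ketone can form, and chelation of the new carbonyl to the OH deactivates the ring against a second acylation.

**Step 3**
Reactants: 4 1-(6-hydroxy-2,4-dimethoxy-3-methylphenyl)ethan-1-one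
Product: 6 5,7-dimethoxy-6-methyl-4H-chromen-4-one, via enaminone 5 (not isolated)
Conditions: DMF-DMA (3 equiv), toluene, 105 °C, 6 h; concentrate; then conc. HCl, CH2Cl2, 40 °C
Reagents that add atoms: N,N-dimethylformamide dimethyl acetal, COC(OC)N(C)C
Why: In this enaminone chromone synthesis the acetyl CH3 condenses with the amide acetal and acid then drives addition–elimination of the phenol oxygen on the β-carbon with loss of Me2NH, and because the only free ortho oxygen is the one para to CH3 the ring can close only to the 6-methyl isomer.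

**Step 4 (key step)**
Reactants: 6 5,7-dimethoxy-6-methyl-4H-chromen-4-one; 7 triacontanoic acid
Product: 10 5,7-dimethoxy-6-methyl-2-nonacosyl-4H-chromen-4-one, via NHPI ester 8 (not isolated), via chromon-2-ylzinc chloride 9 (not isolated)
Conditions: (a) 7 (1.0 equiv), N-hydroxyphthalimide (1.0 equiv), DIC (1.05 equiv), DMAP (5 mol %), THF, 45 °C, 2 h; (b) 6 (2.2 equiv), TMPZnCl·LiCl (2.0 equiv), THF, 25 °C, 1–2 h; (c) a + b, Ni(acac)2 (10 mol %), 2,2′-bipyridine (10 mol %), THF–DMF, 40 °C, 12 h; aq NH4Cl (excess 6 recovered)
Reagents that add atoms: N-hydroxyphthalimide, O=C1c2ccccc2C(=O)N1O (atoms in 8 only); TMPZnCl·LiCl, CC1(C)CCCC(C)(C)N1[Zn]Cl.[Li+].[Cl-] (ZnCl in 9 only)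
Why: Proposed new method: the hindered zinc amide, used without added MgCl2 or BF3 (which would steer metalation to C3), removes the most acidic proton of 6 (C2–H, α to the ring oxygen; C2-zincation of chromones is a known reaction type) to give the β-acylvinyl zinc 9, a d3 donor at what is normally the Michael-acceptor carbon, which transmetalates to (bipy)Ni(I), the Ni(I)–chromonyl then reduces ester 8 by single-electron transfer so that 8 fragments to phthalimide anion, CO2 and the primary nonacosyl radical, and radical capture at nickel followed by reductive elimination from Ni(III) forms C2–C1′; the closest known reaction type is the Ni-catalysed decarboxylative Negishi alkenylation/arylation of in-situ-formed redox-active N-hydroxyphthalimide esters with alkenyl- and (hetero)arylzinc halides, the new element being the TMP-generated chromon-2-ylzinc partner, and no stereocentre is formed.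

**Step 5**
Reactants: 10 5,7-dimethoxy-6-methyl-2-nonacosyl-4H-chromen-4-one
Product: 11 5,7-dihydroxy-6-methyl-2-nonacosyl-4H-chromen-4-one (target)
Conditions: BBr3 (6 equiv), CH2Cl2, 0 → 40 °C, 16 h; ice–water
Reagents that add atoms: none
Why: In this BBr3 aryl methyl ether cleavage the 5-OMe is activated by chelation to C4=O and the 7-OMe is twisted out of conjugation by the flanking CH3 so both are cleaved, while the anhydrous Lewis-acid medium keeps the pyranone closed and so excludes the 6-methyl/8-methyl (Wessely–Moser) scrambling known in hot aqueous HI.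

**Compound list**
1 | 2,6-dimethoxytoluene (1,3-dimethoxy-2-methylbenzene) | COc1cccc(OC)c1C | starting material
2 | 2-(3,5-dimethoxy-4-methylphenyl)-4,4,5,5-tetramethyl-1,3,2-dioxaborolane | COc1cc(cc(OC)c1C)B1OC(C)(C)C(C)(C)O1 | intermediate
3 | 3,5-dimethoxy-4-methylphenol | COc1cc(O)cc(OC)c1C | intermediate
4 | 1-(6-hydroxy-2,4-dimethoxy-3-methylphenyl)ethan-1-one (acetyl flanked by OH and OMe; CH3 between the two OMe) | CC(=O)c1c(O)cc(OC)c(C)c1OC | intermediate
5 | (E)-3-(dimethylamino)-1-(6-hydroxy-2,4-dimethoxy-3-methylphenyl)prop-2-en-1-one | CN(C)/C=C/C(=O)c1c(O)cc(OC)c(C)c1OC | intermediate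
6 | 5,7-dimethoxy-6-methyl-4H-chromen-4-one | COc1cc2occc(=O)c2c(OC)c1C | intermediate
7 | triacontanoic (melissic) acid, n-C29H59CO2H | CCCCCCCCCCCCCCCCCCCCCCCCCCCCCC(=O)O | starting material
8 | 1,3-dioxoisoindolin-2-yl triacontanoate (NHPI ester) | CCCCCCCCCCCCCCCCCCCCCCCCCCCCCC(=O)ON1C(=O)c2ccccc2C1=O | intermediate
9 | (5,7-dimethoxy-6-methyl-4-oxo-4H-chromen-2-yl)zinc chloride (LiCl complex) | COc1cc2oc([Zn]Cl)cc(=O)c2c(OC)c1C | intermediate
10 | 5,7-dimethoxy-6-methyl-2-nonacosyl-4H-chromen-4-one | CCCCCCCCCCCCCCCCCCCCCCCCCCCCCc1cc(=O)c2c(OC)c(C)c(OC)cc2o1 | intermediate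
11 | 5,7-dihydroxy-6-methyl-2-nonacosyl-4H-chromen-4-one (achiral) | CCCCCCCCCCCCCCCCCCCCCCCCCCCCCc1cc(=O)c2c(O)c(C)c(O)cc2o1 | target

**Total step count:** 5. **Longest linear sequence:** 5 (1 → 3 → 4 → 6 → 10 → 11; acid 7 enters at step 4).

**Steps most likely to fail**

Step 4 (key coupling). The risks are slow transmetalation of the electron-poor zinc reagent, some C3 metalation, and addition of the alkyl radical to unmetalated 6. The fallback sets out from 7 and 6 and comes back at 10. Acid 7 is degraded by a Suárez-type Hunsdiecker reaction (PhI(OAc)2, I2, hν, cyclohexane, reflux) to the closed-shell electrophile 1-iodononacosane F1. The same donor 9, made from 6 as before, is then alkylated with F1 in a two-electron palladium alkyl-Negishi coupling (Pd2(dba)3, PCyp3, N-methylimidazole, THF–NMP, 80 °C), giving 10.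

Step 5 (demethylation of the waxy, poorly soluble 10). The risks are a stubborn 7-OMe and forcing conditions that endanger the regiochemistry. The fallback sets out from 6 and comes back at 11 by swapping the protecting groups before the chain is attached.
- 6 is demethylated while still small and soluble (BBr3, CH2Cl2) to 5,7-dihydroxy-6-methyl-4H-chromen-4-one F2.
- It is reprotected (MOMCl, NaH, DMF) as 5,7-bis(methoxymethoxy)-6-methyl-4H-chromen-4-one F3.
- TMPZnCl·LiCl zincates this to [5,7-bis(methoxymethoxy)-6-methyl-4-oxo-4H-chromen-2-yl]zinc chloride F4.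
- Coupling with 8 under the nickel conditions of step 4 gives 5,7-bis(methoxymethoxy)-6-methyl-2-nonacosyl-4H-chromen-4-one F5.
- The acetals are removed with HCl in MeOH–THF at 45 °C to give 11.

Step 1 (borylation/oxidation). The risks are sluggish borylation of the electron-rich arene and over-oxidation of the very electron-rich phenol. The fallback sets out from 1 and comes back at 4, reversing the order in which carbon and oxygen are installed. Friedel–Crafts acetylation of 1 (AcCl, SnCl4, CH2Cl2, 0 °C) goes ortho/para to the methoxy groups and gives 1-(2,4-dimethoxy-3-methylphenyl)ethan-1-one F6. Ketone-directed ortho C–H oxygenation ([RuCl2(p-cymene)]2, K2S2O8, TFA–TFAA, 80 °C) at the only C–H ortho to the acetyl group gives 2-acetyl-3,5-dimethoxy-4-methylphenyl trifluoroacetate F7. This is hydrolysed on aqueous work-up to 4.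

**Further compounds**
F1 | step 4 | 1-iodononacosane | CCCCCCCCCCCCCCCCCCCCCCCCCCCCCI
F2 | step 5 | 5,7-dihydroxy-6-methyl-4H-chromen-4-one | Cc1c(O)cc2occc(=O)c2c1O
F3 | step 5 | 5,7-bis(methoxymethoxy)-6-methyl-4H-chromen-4-one | COCOc1cc2occc(=O)c2c(OCOC)c1C
F4 | step 5 | [5,7-bis(methoxymethoxy)-6-methyl-4-oxo-4H-chromen-2-yl]zinc chloride | COCOc1cc2oc([Zn]Cl)cc(=O)c2c(OCOC)c1C
F5 | step 5 | 5,7-bis(methoxymethoxy)-6-methyl-2-nonacosyl-4H-chromen-4-one | CCCCCCCCCCCCCCCCCCCCCCCCCCCCCc1cc(=O)c2c(OCOC)c(C)c(OCOC)cc2o1
F6 | step 1 | 1-(2,4-dimethoxy-3-methylphenyl)ethan-1-one | CC(=O)c1ccc(OC)c(C)c1OC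
F7 | step 1 | 2-acetyl-3,5-dimethoxy-4-methylphenyl trifluoroacetate | CC(=O)c1c(OC(=O)C(F)(F)F)cc(OC)c(C)c1OC
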